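The cyclopentane is read as a three-carbon unit (the isopropenyl-bearing CH and both ring CH2) joined to a two-carbon unit (the carbinol carbon and the chain-bearing CH). Hydroxyl and side chain are cis on that C2 unit, an acetoacetate pattern, and an isopropenyl group beside a new ring bond marks a ring-opened vinylcyclopropane. A thiyl-radical-catalysed [3+2] cycloaddition of isopropenylcyclopropane to (R)-2-tert-butyl-6-methyl-1,3-dioxin-4-one therefore makes both ring bonds, CH2–C(OH) and CH–CH, and all three stereocentres at once from a cyclopropane and a flat heterocycle. Reduction frees a hydroxy aldehyde that a C30 polyenyl ylide, built from geranyl bromide and crocetin dialdehyde, converts into the carotenoid.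

Key step: step 2

Assumption: (R)-2-tert-butyl-6-methyl-4H-1,3-dioxin-4-one (the pivalaldehyde acetal of the acetoacetic acid enol, from the (R)-3-hydroxybutanoic acid series) and all-E crocetin dialdehyde are taken as purchasable building blocks.

**Route**

Step 1
Reactants: 1 cyclopropyl methyl ketone
Product: 2 isopropenylcyclopropane (prop-1-en-2-ylcyclopropane)
Conditions: Ph3PCH3Br, KOtBu, diglyme, 0 °C → rt; product distilled from the flask
Reagents that add atoms: methyltriphenylphosphonium bromide, C[P+](c1ccccc1)(c1ccccc1)c1ccccc1.[Br-]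
Why: Wittig methylenation of a simple methyl ketone; the high-boiling solvent should allow the volatile alkene to be distilled away from Ph3PO.

Step 2
Reactants: 2 isopropenylcyclopropane; 3 (R)-2-tert-butyl-6-methyl-4H-1,3-dioxin-4-one
Product: 4 (2R,4aR,5S,7aS)-2-tert-butyl-7a-methyl-5-(prop-1-en-2-yl)hexahydrocyclopenta[d][1,3]dioxin-4-one
Conditions: PhSSPh (0.2 equiv), AIBN (0.1 equiv), PhH, 70 °C; 2 added by syringe pump to 3 (3 equiv, excess recovered)
Reagents that add atoms: none
Why: Proposed new method: PhS• adds to the CH2 of the isopropenyl group of 2, the cyclopropylcarbinyl radical opens to the primary radical PhSCH2C(CH3)=CH–CH2CH2•, this adds to C6 of 3 (the β-carbon of the vinylogous carbonate) to give the C5 lactone α-radical, which closes onto the allyl sulfide carbon and expels PhS•, unveiling the isopropenyl group and carrying the chain; the closest known reaction type is the thiyl-radical-catalysed [3+2] cycloaddition of vinylcyclopropanes with acrylates and enol ethers, which has not been shown for a β,β-disubstituted β-alkoxy enoate, although carbon radicals and cuprates are known to add at C6 of such dioxinones. The cyclopentane closes in the 5-exo-trig mode. C7a should be set by attack anti to the tert-butyl group of the acetal, C4a by the cis ring fusion that a five-membered closure onto the same face enforces (oxygen and carbonyl carbon cis), and C5 by the fully substituted alkene terminus turning away from the lactone carbonyl in the transition state (isopropenyl exo). The step needs addition of the unstabilised radical at the hindered oxygen-bearing carbon to outrun its capture by PhSSPh or by a second molecule of 2; excess 3, a low disulfide concentration and slow addition of 2 are meant to secure this, and the polarity match (nucleophilic alkyl radical, electron-poor C6, stabilised α-acyl radical) should fix the regiochemistry.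

Step 3
Reactants: 4 (2R,4aR,5S,7aS)-2-tert-butyl-7a-methyl-5-(prop-1-en-2-yl)hexahydrocyclopenta[d][1,3]dioxin-4-one
Product: 6 (1R,2S,5S)-2-hydroxy-2-methyl-5-(prop-1-en-2-yl)cyclopentane-1-carbaldehyde, via lactol 5 (not isolated)
Conditions: iBu2AlH (1.2 equiv), CH2Cl2, −78 °C; aq. potassium sodium tartrate (KNaC4H4O6), rt
Reagents that add atoms: none
Why: Lactone-to-lactol reduction should stop at the aluminium hemiacetal at low temperature; on work-up lactol 5 opens and the hemiacetal of the tertiary alcohol loses pivalaldehyde, freeing aldehyde and hydroxyl together with no stereocentre touched.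

Step 4
Reactants: 7 geranyl bromide ((2E)-1-bromo-3,7-dimethylocta-2,6-diene)
Product: 8 diethyl [(2E)-3,7-dimethylocta-2,6-dien-1-yl]phosphonate
Conditions: P(OEt)3 (1.5 equiv), neat, 120 °C, EtBr distilled off
Reagents that add atoms: triethyl phosphite, CCOP(OCC)OCC
Why: Michaelis–Arbuzov reaction of a primary allylic bromide; SN2 attack by phosphorus should keep the E double bond.

Step 5
Reactants: 8 diethyl [(2E)-3,7-dimethylocta-2,6-dien-1-yl]phosphonate; 9 crocetin dialdehyde (all-E 2,6,11,15-tetramethylhexadeca-2,4,6,8,10,12,14-heptaenedial)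
Product: 11 all-E 2,6,11,15,19,23-hexamethyltetracosa-2,4,6,8,10,12,14,16,18,22-decaenal, via sodium phosphonate carbanion 10 (not isolated)
Conditions: NaH, THF, 0 °C; then added slowly to 9 (3 equiv), THF/CH2Cl2, 0 °C → rt
Reagents that add atoms: none
Why: Horner–Wadsworth–Emmons olefination: the allylic phosphonate carbanion should react at its α-carbon and give the E alkene, while inverse addition to excess 9 (recoverable) should keep the second formyl group untouched.

Step 6
Reactants: 11 all-E 2,6,11,15,19,23-hexamethyltetracosa-2,4,6,8,10,12,14,16,18,22-decaenal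
Product: 12 all-E 2,6,11,15,19,23-hexamethyltetracosa-2,4,6,8,10,12,14,16,18,22-decaen-1-ol
Conditions: NaBH4, MeOH/THF, 0 °C
Reagents that add atoms: none
Why: Borohydride reduction should take the conjugated aldehyde in 1,2-fashion to the primary polyenyl alcohol without touching the polyene.

Step 7
Reactants: 12 all-E 2,6,11,15,19,23-hexamethyltetracosa-2,4,6,8,10,12,14,16,18,22-decaen-1-ol
Product: 13 [all-E 2,6,11,15,19,23-hexamethyltetracosa-2,4,6,8,10,12,14,16,18,22-decaen-1-yl]triphenylphosphonium bromide
Conditions: PPh3·HBr (1.05 equiv), MeOH/CH2Cl2, rt, dark, argon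
Reagents that add atoms: triphenylphosphine hydrobromide, [Br-].[PH+](c1ccccc1)(c1ccccc1)c1ccccc1
Why: Acid ionises the polyenylic alcohol and PPh3 should capture the delocalised cation at the terminal carbon, which keeps full conjugation (standard formation of carotenoid Wittig salts).

Step 8
Reactants: 13 the C30 phosphonium bromide; 6 (1R,2S,5S)-2-hydroxy-2-methyl-5-(prop-1-en-2-yl)cyclopentane-1-carbaldehyde
Product: 16 (1S,2R,3S)-1-methyl-2-[(1E,3E,5E,7E,9E,11E,13E,15E,17E,19E)-3,7,12,16,20,24-hexamethylpentacosa-1,3,5,7,9,11,13,15,17,19,23-undecaen-1-yl]-3-(prop-1-en-2-yl)cyclopentan-1-ol, via C30 ylide 14 (not isolated), via Z-isomer 15 (not isolated)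
Conditions: NaN(SiMe3)2, THF, −78 → 0 °C; 6, −78 °C → rt; then I2 (cat.), CH2Cl2, visible light
Reagents that add atoms: none
Why: Wittig olefination: the delocalised, weakly basic ylide 14 should leave the tertiary hydroxyl alone and give the new disubstituted double bond as an E/Z mixture, which iodine-catalysed equilibration should funnel from the hindered Z-isomer 15 to the all-E target; the ring stereocentres are not involved, the formyl-bearing carbon already holding its more stable configuration.

**Compound list**

1 | cyclopropyl methyl ketone | CC(=O)C1CC1 | starting material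
2 | isopropenylcyclopropane | C=C(C)C1CC1 | intermediate
3 | (R)-2-tert-butyl-6-methyl-4H-1,3-dioxin-4-one | CC1=CC(=O)O[C@H](C(C)(C)C)O1 | starting material
4 | (2R,4aR,5S,7aS)-2-tert-butyl-7a-methyl-5-(prop-1-en-2-yl)hexahydrocyclopenta[d][1,3]dioxin-4-one (cis-fused; tert-butyl, 7a-methyl, H-4a and isopropenyl on the same face) | C=C(C)[C@H]1CC[C@]2(C)O[C@@H](C(C)(C)C)OC(=O)[C@H]12 | intermediate
5 | lactol of 4 (C4 carbonyl reduced to CH–OH, both C4 epimers, other centres as in 4) | C=C(C)[C@H]1CC[C@]2(C)O[C@@H](C(C)(C)C)OC(O)[C@H]12 | intermediate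
6 | (1R,2S,5S)-2-hydroxy-2-methyl-5-(prop-1-en-2-yl)cyclopentane-1-carbaldehyde | C=C(C)[C@H]1CC[C@](C)(O)[C@@H]1C=O | intermediate
7 | geranyl bromide | CC(C)=CCC/C(C)=C/CBr | starting material
8 | diethyl [(2E)-3,7-dimethylocta-2,6-dien-1-yl]phosphonate | CC(C)=CCC/C(C)=C/CP(=O)(OCC)OCC | intermediate
9 | crocetin dialdehyde (all-E) | O=C/C(C)=C/C=C/C(C)=C/C=C/C=C(C)/C=C/C=C(C)/C=O | starting material
10 | sodium salt of the α-carbanion of 8 | CC(C)=CCC/C(C)=C/[CH-]P(=O)(OCC)OCC.[Na+] | intermediate
11 | all-E 2,6,11,15,19,23-hexamethyltetracosa-2,4,6,8,10,12,14,16,18,22-decaenal | CC(C)=CCC/C(C)=C/C=C/C(C)=C/C=C/C(C)=C/C=C/C=C(C)/C=C/C=C(C)/C=O | intermediate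
12 | all-E 2,6,11,15,19,23-hexamethyltetracosa-2,4,6,8,10,12,14,16,18,22-decaen-1-ol | CC(C)=CCC/C(C)=C/C=C/C(C)=C/C=C/C(C)=C/C=C/C=C(C)/C=C/C=C(C)/CO | intermediate
13 | triphenylphosphonium bromide of 12 (PPh3+ in place of OH) | CC(C)=CCC/C(C)=C/C=C/C(C)=C/C=C/C(C)=C/C=C/C=C(C)/C=C/C=C(C)/C[P+](c1ccccc1)(c1ccccc1)c1ccccc1.[Br-] | intermediate
14 | ylide of 13 | CC(C)=CCC/C(C)=C/C=C/C(C)=C/C=C/C(C)=C/C=C/C=C(C)/C=C/C=C(C)/[CH-][P+](c1ccccc1)(c1ccccc1)c1ccccc1 | intermediate
15 | Z-isomer of 16 at the double bond next to the ring, all else as in 16 | C=C(C)[C@H]1CC[C@](C)(O)[C@@H]1\C=C/C(C)=C/C=C/C(C)=C/C=C/C=C(C)/C=C/C=C(C)/C=C/C=C(\C)CCC=C(C)C | intermediate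
16 | (1S,2R,3S)-1-methyl-2-[(all-E)-3,7,12,16,20,24-hexamethylpentacosa-1,3,5,7,9,11,13,15,17,19,23-undecaen-1-yl]-3-(prop-1-en-2-yl)cyclopentan-1-ol | C=C(C)[C@H]1CC[C@](C)(O)[C@@H]1/C=C/C(C)=C/C=C/C(C)=C/C=C/C=C(C)/C=C/C=C(C)/C=C/C=C(\C)CCC=C(C)C | target

**Step count**

Total step count: 8. Longest linear sequence: 5 steps (steps 4 to 8, from geranyl bromide).

**Steps most likely to fail**

Step 2. The chain may stall because the primary radical adds too slowly to the hindered, oxygen-bearing C6 and is drained by capture with the disulfide or by oligomerisation with 2. Ring closure with the alkene on the endo face would also erode the configuration at C5. The fallback uses known chemistry and sets out from 3. Conjugate addition of lithium bis(4-methylpent-3-enyl)cuprate (from 5-bromo-2-methylpent-2-ene, tBuLi, CuI; Et2O, −78 °C) anti to the tert-butyl group should give (2R,6S)-2-tert-butyl-6-methyl-6-(4-methylpent-3-en-1-yl)-1,3-dioxan-4-one F1. Allylic oxidation of the E-methyl group (SeO2 cat., tBuOOH, CH2Cl2) should give the allylic alcohol F2, and PPh3/CCl4 the allylic chloride F3. The lactone enolate (LiN(iPr)2, THF, −78 °C) should then close the cyclopentane by intramolecular SN2′ displacement in the 5-exo mode, forming the isopropenyl group. The route is rejoined at 4.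

Step 3. Over-reduction of the aluminium hemiacetal, or a lactol that does not collapse cleanly, would give mixtures of diol, lactol and aldehyde. The fallback sets out from 4. Full reduction with LiAlH4 (THF, 0 °C) should give (1S,2S,3S)-2-(hydroxymethyl)-1-methyl-3-(prop-1-en-2-yl)cyclopentan-1-ol F4. Oxidation of the primary alcohol alone with TEMPO (cat.)/PhI(OAc)2 in CH2Cl2 then returns to 6.

Step 8. The bulky ylide may attack the hindered, enolisable β-hydroxy aldehyde slowly, so that β-elimination of water or retro-aldol ring opening competes, and the Z to E equilibration may stay incomplete. The fallback reverses the polarity of the coupling and sets out from 4 through the diol F4 (made as in the fallback to step 3); steps 6 and 7 are then not needed. A Mitsunobu reaction with 1-phenyl-1H-tetrazole-5-thiol (PPh3, DIAD) should give the primary tetrazolyl sulfide F5. Oxidation with H2O2 and (NH4)6Mo7O24 should give the sulfone F6, and Et3SiOTf/2,6-lutidine its tertiary triethylsilyl ether F7. Julia–Kocienski olefination of F7 with aldehyde 11 (KN(SiMe3)2, DME, −60 °C → rt) should form the E double bond next to the ring and give the triethylsilyl ether of the carotenoid F8. Bu4NF in THF then gives 16, where the route is rejoined.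

**Further compounds**

F1 | step 2 | (2R,6S)-2-tert-butyl-6-methyl-6-(4-methylpent-3-en-1-yl)-1,3-dioxan-4-one | CC(C)=CCC[C@]1(C)O[C@@H](C(C)(C)C)OC(=O)C1
F2 | step 2 | (2R,6S)-2-tert-butyl-6-[(3E)-5-hydroxy-4-methylpent-3-en-1-yl]-6-methyl-1,3-dioxan-4-one | OC/C(C)=C/CC[C@]1(C)O[C@@H](C(C)(C)C)OC(=O)C1
F3 | step 2 | (2R,6S)-2-tert-butyl-6-[(3E)-5-chloro-4-methylpent-3-en-1-yl]-6-methyl-1,3-dioxan-4-one | ClC/C(C)=C/CC[C@]1(C)O[C@@H](C(C)(C)C)OC(=O)C1
F4 | step 3 | (1S,2S,3S)-2-(hydroxymethyl)-1-methyl-3-(prop-1-en-2-yl)cyclopentan-1-ol | C=C(C)[C@H]1CC[C@](C)(O)[C@@H]1CO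
F5 | step 8 | 1-phenyl-1H-tetrazol-5-yl sulfide of F4 (sulfur in place of the primary oxygen, ring configuration as in F4) | C=C(C)[C@H]1CC[C@](C)(O)[C@@H]1CSc1nnnn1-c1ccccc1
F6 | step 8 | sulfone of F5 | C=C(C)[C@H]1CC[C@](C)(O)[C@@H]1CS(=O)(=O)c1nnnn1-c1ccccc1
F7 | step 8 | triethylsilyl ether of F6 at the tertiary hydroxyl | C=C(C)[C@H]1CC[C@](C)(O[Si](CC)(CC)CC)[C@@H]1CS(=O)(=O)c1nnnn1-c1ccccc1
F8 | step 8 | triethylsilyl ether of 16 | C=C(C)[C@H]1CC[C@](C)(O[Si](CC)(CC)CC)[C@@H]1/C=C/C(C)=C/C=C/C(C)=C/C=C/C=C(C)/C=C/C=C(C)/C=C/C=C(\C)CCC=C(C)C
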